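Its constants are invented; the result is computed.

Ring closure is slow, with a half-life of 43.3 s for an activated form left to itself, and in that time substrate can catch the form first.

    substrate + activated form → open dimer (k1 = 31 M⁻¹ s⁻¹)
    activated form → ring (k2 = 0.016 s⁻¹)
    substrate + activator → activated form (k3 = 18 M⁻¹ s⁻¹)
    substrate + activated form → side product (k4 = 16 M⁻¹ s⁻¹)

| setting | autumn | spring | winter | midnight |
|---|---|---|---|---|
| substrate | 0.60 mM | 1.0 mM | 1.5 mM | 2.5 mM |
| activator | 1.00 equiv | 1.00 equiv | 1.00 equiv | 1.00 equiv |
| time | 80 s | 80 s | 80 s | 80 s |

- share of ring in all that became ring or open dimer or side product for autumn, spring, winter, midnight, in this order
- the shape of the row from first to last (rises all the way / falls all the way / falls, then rises / hardly changes / rises, then falls)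

- percent here means substrate units held: one open dimer or side product counts as two
- "hardly changes" means that all values lie within two and a half points (for a concentration: within two and a half percent of the largest)
- run time (autumn): 80 s

Substrate is the limiting reagent, since it is spent once in activation and again in each open dimer or side product, while activator is spent once. Its ledger has these entries.

The first entry is substrate not yet taken up. Counting turnovers of activation at the charged levels gives 0.864 in the autumn flask, under one, so substrate should stand over there at the end. The midnight flask gets 3.60, so it should run much further down.

The second entry is activated form still waiting, which the asked share leaves out.

The third entry is ring, one unit per closure, and the fourth is open dimer and side product, two units per capture. Closure runs at its rate constant, and capture runs at the two capture constants added, times the substrate level. The two are equal at the crossing concentration 0.340 mM, the substrate level at which an activated form is as likely to close as to be caught. Because capture books two units, ring takes at any moment a share of the new product units equal to the crossing concentration divided by the crossing concentration plus twice the substrate level.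

The crossing concentration lies below every charge. Putting the charges into this share gives 22.1%, 14.5%, 10.2% and 6.37%. Substrate can fall but not rise, so these are floors. My reckoning by hand goes this far: the row should fall, standing above these floors, and it gives no closer values.

The forecast gives 30.5%, 25.5%, 22.8% and 19.6%, a row that falls all the way, holding that “higher starting concentration favours the two-unit products”. Its last value stands above my floor.

The simulation gives 31.5%, 25.9%, 22.7% and 20.0%, a row that falls all the way.

At the end of the autumn run substrate stands at 0.245 mM, below the crossing concentration, so closure there runs 1.39 times as fast as capture into open dimer and side product together. In the midnight flask substrate is still 0.395 mM at 40.0 s, above the crossing concentration, and it reaches 0.109 mM at 80.0 s, where closure runs 3.12 times as fast as capture, and the ring share of that flask stands at 20.0%, above its floor of 6.37%.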